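**Retrosynthetic overview**

- The strategy rests on the methyl-bearing stereocentre, the benzylic CH on C6 of the chromene. It lies 1,3 to the methyl-bearing alkene carbon on C2 of the benzofuran, so the two carbons map onto the β-carbon and the carbonyl carbon of an (E)-enone.
- Target ⇒ (desilylation, then C(sp2)–CH3 Negishi disconnection) (S,Z)-enol triflate ⇒ chromenyl benzofuranyl enone + Me2Zn (asymmetric conjugate methylation with O-triflation of the enolate).
- Enone ⇒ (silylation, MnO2 oxidation) benzofuranyl carbinol ⇒ 5-iodo-2,4-dihydroxyacetophenone + aryl enynol (Sonogashira coupling with furan ring closure).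
- Enynol ⇒ (E)-enal + ethynylmagnesium bromide; enal ⇒ 6-bromochromene (Br/Li exchange, vinylogous formylation) ⇒ 4-bromo-3-methoxyphenol + 3-chloro-3-methylbut-1-yne.
- Ring order: the pyran ring of the chromene first (step 2), then the furan ring of the benzofuran (step 6); both benzene rings are bought and the key step closes no ring.

Key step: step 9

Assumption: the ligand L, the BINOL-derived N,N-bis(1-phenylethyl)phosphoramidite (Feringa's diastereomer, with both 1-phenylethyl centres opposite in descriptor to the BINOL axis), is taken to be the enantiomer that delivers methyl to the Si face of the β-carbon.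

**Route**

Step 1
Reactants: 1 4-bromo-3-methoxyphenol; 2 3-chloro-3-methylbut-1-yne
Product: 3 1-bromo-2-methoxy-4-[(2-methylbut-3-yn-2-yl)oxy]benzene
Conditions: K2CO3, KI, CuI (cat.), acetone, reflux
Reagents that add atoms: none
Why: Copper-assisted O-alkylation of a phenoxide with a tertiary propargylic chloride is the standard entry to aryl 1,1-dimethylpropargyl ethers, and the aryl bromide and methyl ether are inert to carbonate.

Step 2
Reactants: 3 1-bromo-2-methoxy-4-[(2-methylbut-3-yn-2-yl)oxy]benzene
Product: 6 6-bromo-7-methoxy-2,2-dimethyl-2H-chromene, via allenylphenol 4 (not isolated), via ortho-quinone methide 5 (not isolated)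
Conditions: N,N-diethylaniline, 190 °C
Reagents that add atoms: none
Why: Aromatic propargyl Claisen rearrangement, 1,5-hydrogen shift and oxa-6π electrocyclisation close the pyran ring, and the [3,3] shift should go to the unhindered ring carbon para to the methoxy group rather than to the carbon flanked by both oxygens, giving the linear 6-bromo-7-methoxy isomer.

Step 3
Reactants: 6 6-bromo-7-methoxy-2,2-dimethyl-2H-chromene; 7 (E)-3-(dimethylamino)prop-2-enal
Product: 10 (E)-3-(7-methoxy-2,2-dimethyl-2H-chromen-6-yl)prop-2-enal, via aryllithium 8 (not isolated), via lithium amino-alkoxide 9 (not isolated)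
Conditions: n-BuLi, THF, −78 °C; then 7, −78 → 0 °C; then 1 M aq. HCl, 0 °C
Reagents that add atoms: water, O
Why: Bromine–lithium exchange, 1,2-addition of the aryllithium to the vinylogous formamide, and acid-promoted ionisation and hydrolysis of the resulting vinylogous iminium ion (a vinylogous Bouveault formylation) should give the conjugated (E)-enal directly, the electron-rich aryl group assisting the ionisation.

Step 4
Reactants: 10 (E)-3-(7-methoxy-2,2-dimethyl-2H-chromen-6-yl)prop-2-enal; 11 ethynylmagnesium bromide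
Product: 12 rac-(E)-1-(7-methoxy-2,2-dimethyl-2H-chromen-6-yl)pent-1-en-4-yn-3-ol
Conditions: THF, 0 °C; then aq. NH4Cl
Reagents that add atoms: none
Why: Grignard 1,2-addition of the hard alkynyl nucleophile to the enal carbonyl gives the propargylic alcohol, whose racemic carbinol centre is of no consequence because it is oxidised in step 7.

Step 5
Reactants: 13 1-(2,4-dihydroxyphenyl)ethanone
Product: 14 1-(2,4-dihydroxy-5-iodophenyl)ethanone
Conditions: ICl, AcOH, rt
Reagents that add atoms: iodine monochloride, ClI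
Why: Electrophilic aromatic iodination is directed to C5, which is ortho to the free 4-hydroxyl, para to the chelated 2-hydroxyl and less hindered than C3; the 3-iodo isomer and any di-iodide are to be removed by crystallisation.

Step 6
Reactants: 12 rac-(E)-1-(7-methoxy-2,2-dimethyl-2H-chromen-6-yl)pent-1-en-4-yn-3-ol; 14 1-(2,4-dihydroxy-5-iodophenyl)ethanone
Product: 16 rac-1-{6-hydroxy-2-[(E)-1-hydroxy-3-(7-methoxy-2,2-dimethyl-2H-chromen-6-yl)prop-2-en-1-yl]benzofuran-5-yl}ethanone, via alkynylphenol 15 (not isolated)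
Conditions: Pd(PPh3)2Cl2 (cat.), CuI (cat.), Et3N, DMF, rt → 60 °C
Reagents that add atoms: none
Why: Sonogashira coupling of the aryl iodide with the terminal alkyne followed by 5-endo-dig addition of the ortho hydroxyl to the metal-activated alkyne closes the furan ring, and only the 4-hydroxyl is ortho to the alkyne, so a single benzofuran can form.

Step 7
Reactants: 16 rac-1-{6-hydroxy-2-[(E)-1-hydroxy-3-(7-methoxy-2,2-dimethyl-2H-chromen-6-yl)prop-2-en-1-yl]benzofuran-5-yl}ethanone
Product: 17 (E)-1-(5-acetyl-6-hydroxybenzofuran-2-yl)-3-(7-methoxy-2,2-dimethyl-2H-chromen-6-yl)prop-2-en-1-one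
Conditions: MnO2 (activated, excess), CH2Cl2, rt
Reagents that add atoms: none
Why: MnO2 oxidation is selective for the allylic, heteroaryl-activated secondary alcohol under neutral conditions and should leave the chelated phenol and the chromene alkene untouched.

Step 8
Reactants: 17 (E)-1-(5-acetyl-6-hydroxybenzofuran-2-yl)-3-(7-methoxy-2,2-dimethyl-2H-chromen-6-yl)prop-2-en-1-one
Product: 18 (E)-1-{5-acetyl-6-[(tert-butyldimethylsilyl)oxy]benzofuran-2-yl}-3-(7-methoxy-2,2-dimethyl-2H-chromen-6-yl)prop-2-en-1-one
Conditions: TBSCl, imidazole, DMAP (cat.), DMF, rt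
Reagents that add atoms: tert-butyldimethylsilyl chloride, CC(C)(C)[Si](C)(C)Cl
Why: Corey silylation of the only hydroxyl removes the acidic proton that would consume dimethylzinc, and imidazole is too weak a base to enolise the methyl ketone.

Step 9
Reactants: 18 (E)-1-{5-acetyl-6-[(tert-butyldimethylsilyl)oxy]benzofuran-2-yl}-3-(7-methoxy-2,2-dimethyl-2H-chromen-6-yl)prop-2-en-1-one; 19 dimethylzinc
Product: 21 (1Z,3S)-1-{5-acetyl-6-[(tert-butyldimethylsilyl)oxy]benzofuran-2-yl}-3-(7-methoxy-2,2-dimethyl-2H-chromen-6-yl)but-1-en-1-yl trifluoromethanesulfonate, via methylzinc enolate 20 (not isolated)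
Conditions: Cu(OTf)2 (5 mol %), L (10 mol %) of the appropriate hand, Me2Zn (2 equiv), toluene, −20 → 0 °C; then Tf2O (2.5 equiv), 0 °C → rt; aq. NaHCO3 quench
Reagents that add atoms: trifluoromethanesulfonic anhydride, O=S(=O)(OS(=O)(=O)C(F)(F)F)C(F)(F)F
Why: Cu(OTf)2 is reduced by Me2Zn to a monovalent copper–phosphoramidite complex that is methylated by transmetalation, binds the enone alkene in its s-cis conformation, forms the C–CH3 bond at the β-carbon and releases methylzinc enolate 20, which Tf2O sulfonylates on oxygen. The closest known reaction type is the copper/phosphoramidite-catalysed enantioselective 1,4-addition of dialkylzinc reagents to chalcones and other acyclic enones with in situ trapping of the zinc enolate by triflic anhydride. No ring is closed; one C–C bond and one stereocentre are formed. The S configuration should result from ligand-controlled delivery of methyl to the Si face of the β-carbon of the (E)-enone, the binaphthyl backbone and the two 1-phenylethyl groups shielding the Re face. The step also needs the Z-enolate, which follows from the s-cis conformation preferred by an aryl enone without an α-substituent (enolate oxygen and new stereogenic carbon cis, also the thermodynamically preferred aryl ketone enolate), so that triflate occupies the position the alkene methyl must take. Chemoselectivity rests on the inertness of Me2Zn towards the aryl methyl ketone and the aryl silyl ether, on the absence of any base able to enolise the acetyl group, and on the hard sulfonyl electrophile attacking enolate oxygen rather than carbon.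

Step 10
Reactants: 21 (1Z,3S)-1-{5-acetyl-6-[(tert-butyldimethylsilyl)oxy]benzofuran-2-yl}-3-(7-methoxy-2,2-dimethyl-2H-chromen-6-yl)but-1-en-1-yl trifluoromethanesulfonate; 22 methylzinc chloride
Product: 23 1-{6-[(tert-butyldimethylsilyl)oxy]-2-[(2E,4S)-4-(7-methoxy-2,2-dimethyl-2H-chromen-6-yl)pent-2-en-2-yl]benzofuran-5-yl}ethanone
Conditions: Pd(PPh3)4 (5 mol %), MeZnCl, THF, rt → 50 °C
Reagents that add atoms: none
Why: In this Negishi coupling, oxidative addition of zerovalent palladium to the alkenyl triflate, transmetalation and reductive elimination all proceed with retention at the sp2 carbon, so methyl takes the place of triflate cis to the stereogenic carbon (E-alkene), while MeZnCl leaves the aryl ketone, the silyl ether and the stereocentre alone.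

Step 11
Reactants: 23 1-{6-[(tert-butyldimethylsilyl)oxy]-2-[(2E,4S)-4-(7-methoxy-2,2-dimethyl-2H-chromen-6-yl)pent-2-en-2-yl]benzofuran-5-yl}ethanone
Product: 24 1-{6-hydroxy-2-[(2E,4S)-4-(7-methoxy-2,2-dimethyl-2H-chromen-6-yl)pent-2-en-2-yl]benzofuran-5-yl}ethanone (CNP0347774.1)
Conditions: TBAF, AcOH (1:1), THF, 0 °C
Reagents that add atoms: none
Why: Fluoride cleaves the aryl silyl ether, and the acetic acid buffer keeps the medium from becoming basic enough to isomerise the skipped alkene through the doubly activated benzylic–allylic C–H and erode the stereocentre.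

**Compound list**

1 | 4-bromo-3-methoxyphenol | COc1cc(O)ccc1Br | starting material
2 | 3-chloro-3-methylbut-1-yne | CC(C)(Cl)C#C | starting material
3 | 1-bromo-2-methoxy-4-[(2-methylbut-3-yn-2-yl)oxy]benzene | COc1cc(OC(C)(C)C#C)ccc1Br | intermediate
4 | 4-bromo-5-methoxy-2-(3-methylbuta-1,2-dien-1-yl)phenol | COc1cc(O)c(C=C=C(C)C)cc1Br | intermediate
5 | 4-bromo-3-methoxy-6-(3-methylbut-2-en-1-ylidene)cyclohexa-2,4-dien-1-one | O=C1C=C(OC)C(Br)=CC1=CC=C(C)C | intermediate
6 | 6-bromo-7-methoxy-2,2-dimethyl-2H-chromene | COc1cc2c(cc1Br)C=CC(C)(C)O2 | intermediate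
7 | (E)-3-(dimethylamino)prop-2-enal | CN(C)/C=C/C=O | starting material
8 | (7-methoxy-2,2-dimethyl-2H-chromen-6-yl)lithium | COc1cc2c(cc1[Li])C=CC(C)(C)O2 | intermediate
9 | lithium rac-(E)-3-(dimethylamino)-1-(7-methoxy-2,2-dimethyl-2H-chromen-6-yl)prop-2-en-1-olate | COc1cc2c(cc1C(O[Li])/C=C/N(C)C)C=CC(C)(C)O2 | intermediate
10 | (E)-3-(7-methoxy-2,2-dimethyl-2H-chromen-6-yl)prop-2-enal | COc1cc2c(cc1/C=C/C=O)C=CC(C)(C)O2 | intermediate
11 | ethynylmagnesium bromide | C#C[Mg]Br | starting material
12 | rac-(E)-1-(7-methoxy-2,2-dimethyl-2H-chromen-6-yl)pent-1-en-4-yn-3-ol | COc1cc2c(cc1/C=C/C(O)C#C)C=CC(C)(C)O2 | intermediate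
13 | 1-(2,4-dihydroxyphenyl)ethanone | CC(=O)c1ccc(O)cc1O | starting material
14 | 1-(2,4-dihydroxy-5-iodophenyl)ethanone | CC(=O)c1cc(I)c(O)cc1O | intermediate
15 | rac-1-{2,4-dihydroxy-5-[(E)-3-hydroxy-5-(7-methoxy-2,2-dimethyl-2H-chromen-6-yl)pent-4-en-1-yn-1-yl]phenyl}ethanone | COc1cc2c(cc1/C=C/C(O)C#Cc1cc(C(C)=O)c(O)cc1O)C=CC(C)(C)O2 | intermediate
16 | rac-1-{6-hydroxy-2-[(E)-1-hydroxy-3-(7-methoxy-2,2-dimethyl-2H-chromen-6-yl)prop-2-en-1-yl]benzofuran-5-yl}ethanone | COc1cc2c(cc1/C=C/C(O)c1cc3cc(C(C)=O)c(O)cc3o1)C=CC(C)(C)O2 | intermediate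
17 | (E)-1-(5-acetyl-6-hydroxybenzofuran-2-yl)-3-(7-methoxy-2,2-dimethyl-2H-chromen-6-yl)prop-2-en-1-one | COc1cc2c(cc1/C=C/C(=O)c1cc3cc(C(C)=O)c(O)cc3o1)C=CC(C)(C)O2 | intermediate
18 | (E)-1-{5-acetyl-6-[(tert-butyldimethylsilyl)oxy]benzofuran-2-yl}-3-(7-methoxy-2,2-dimethyl-2H-chromen-6-yl)prop-2-en-1-one | COc1cc2c(cc1/C=C/C(=O)c1cc3cc(C(C)=O)c(O[Si](C)(C)C(C)(C)C)cc3o1)C=CC(C)(C)O2 | intermediate
19 | dimethylzinc | C[Zn]C | starting material
20 | methylzinc (1Z,3S)-1-{5-acetyl-6-[(tert-butyldimethylsilyl)oxy]benzofuran-2-yl}-3-(7-methoxy-2,2-dimethyl-2H-chromen-6-yl)but-1-en-1-olate | COc1cc2c(cc1[C@@H](C)/C=C(\O[Zn]C)c1cc3cc(C(C)=O)c(O[Si](C)(C)C(C)(C)C)cc3o1)C=CC(C)(C)O2 | intermediate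
21 | (1Z,3S)-1-{5-acetyl-6-[(tert-butyldimethylsilyl)oxy]benzofuran-2-yl}-3-(7-methoxy-2,2-dimethyl-2H-chromen-6-yl)but-1-en-1-yl trifluoromethanesulfonate | COc1cc2c(cc1[C@@H](C)/C=C(\OS(=O)(=O)C(F)(F)F)c1cc3cc(C(C)=O)c(O[Si](C)(C)C(C)(C)C)cc3o1)C=CC(C)(C)O2 | intermediate
22 | methylzinc chloride | C[Zn]Cl | starting material
23 | 1-{6-[(tert-butyldimethylsilyl)oxy]-2-[(2E,4S)-4-(7-methoxy-2,2-dimethyl-2H-chromen-6-yl)pent-2-en-2-yl]benzofuran-5-yl}ethanone | COc1cc2c(cc1[C@@H](C)/C=C(\C)c1cc3cc(C(C)=O)c(O[Si](C)(C)C(C)(C)C)cc3o1)C=CC(C)(C)O2 | intermediate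
24 | 1-{6-hydroxy-2-[(2E,4S)-4-(7-methoxy-2,2-dimethyl-2H-chromen-6-yl)pent-2-en-2-yl]benzofuran-5-yl}ethanone | COc1cc2c(cc1[C@@H](C)/C=C(\C)c1cc3cc(C(C)=O)c(O)cc3o1)C=CC(C)(C)O2 | target

**Step count**

Total: 11 steps. Longest linear sequence: 10 steps (steps 1–4 and 6–11, from 4-bromo-3-methoxyphenol); step 5 is a one-step branch.

**Steps most likely to fail, with fallbacks**

Step 9. Methyl transfer from Me2Zn may be sluggish, the ligand may give insufficient facial discrimination on this heteroaryl enone, or triflation of the zinc enolate may be incomplete. The fallback separates bond formation from enantio-induction and sets out from 18. Conjugate addition of Me2CuLi (THF, −78 °C) gives the lithium Z-enolate, which is trapped in the same flask with N-(5-chloropyridin-2-yl)bis(trifluoromethanesulfonyl)imide. This should give the racemic (Z)-enol triflate F1. Preparative chromatography on a polysaccharide chiral stationary phase then separates the (S,Z)-enantiomer from its (R,Z)-antipode F2, which is discarded. The route is rejoined at 21.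

Step 6. The one-pot coupling and ring closure may stall at the uncyclised alkynylphenol, the enynol may homocouple, or the doubly activated carbinol may ionise on prolonged heating. The fallback runs coupling and ring closure as separate, protected operations and sets out from 14 and 12. Acetylation of 14 (Ac2O, pyridine) gives 4-acetyl-6-iodo-1,3-phenylene diacetate F3, a more electron-poor iodide that cannot cyclise. Sonogashira coupling with 12 at room temperature (Pd(PPh3)2Cl2, CuI, Et3N, THF) gives the alkynyl diacetate F4. Cs2CO3 in MeOH/DMF at 60 °C then removes both acetates and closes the furan ring by base-mediated 5-endo-dig attack of the phenoxide. The route is rejoined at 16.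

Step 3. Ionisation and hydrolysis of the amino-alkoxide adduct may be incomplete, or the acidic work-up may damage the chromene alkene. The fallback sets out from 6. Bromine–lithium exchange (n-BuLi, THF, −78 °C) and quenching with DMF give 7-methoxy-2,2-dimethyl-2H-chromene-6-carbaldehyde F5. Wittig olefination with (triphenylphosphoranylidene)acetaldehyde (toluene, 80 °C) then extends it by two carbons to the (E)-enal under neutral conditions. The route is rejoined at 10.

**Further compounds**

F1 | step 9 | rac-(Z)-1-{5-acetyl-6-[(tert-butyldimethylsilyl)oxy]benzofuran-2-yl}-3-(7-methoxy-2,2-dimethyl-2H-chromen-6-yl)but-1-en-1-yl trifluoromethanesulfonate | COc1cc2c(cc1C(C)/C=C(\OS(=O)(=O)C(F)(F)F)c1cc3cc(C(C)=O)c(O[Si](C)(C)C(C)(C)C)cc3o1)C=CC(C)(C)O2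
F2 | step 9 | (1Z,3R)-1-{5-acetyl-6-[(tert-butyldimethylsilyl)oxy]benzofuran-2-yl}-3-(7-methoxy-2,2-dimethyl-2H-chromen-6-yl)but-1-en-1-yl trifluoromethanesulfonate | COc1cc2c(cc1[C@H](C)/C=C(\OS(=O)(=O)C(F)(F)F)c1cc3cc(C(C)=O)c(O[Si](C)(C)C(C)(C)C)cc3o1)C=CC(C)(C)O2
F3 | step 6 | 4-acetyl-6-iodo-1,3-phenylene diacetate | CC(=O)Oc1cc(OC(C)=O)c(C(C)=O)cc1I
F4 | step 6 | rac-4-acetyl-6-[(E)-3-hydroxy-5-(7-methoxy-2,2-dimethyl-2H-chromen-6-yl)pent-4-en-1-yn-1-yl]-1,3-phenylene diacetate | COc1cc2c(cc1/C=C/C(O)C#Cc1cc(C(C)=O)c(OC(C)=O)cc1OC(C)=O)C=CC(C)(C)O2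
F5 | step 3 | 7-methoxy-2,2-dimethyl-2H-chromene-6-carbaldehyde | COc1cc2c(cc1C=O)C=CC(C)(C)O2
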